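**Retrosynthetic overview**
- The pyranone C-ring is opened to an o-hydroxyaryl 1,3-diketone, which comes from a late C-acylation of an A-ring ketone enolate (already carrying the 1,1-dimethylallyl group and the future 3-prenyl chain) with a B-ring aroyl chloride.
- The 1,1-dimethylallyl group is set by an aromatic Claisen rearrangement of a prenyl ether whose para position is blocked by the acyl group; the ketone comes from directed ortho-lithiation plus a Weinreb amide.
- The phloroglucinol oxygen pattern of ring A is made from resorcinol by Ir-catalysed meta C–H borylation and oxidation; the side-chain amide comes from a Johnson–Claisen rearrangement.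
- Ring B comes from resorcinol by Vilsmeier formylation, allylation and Pinnick oxidation.
- Ring order: A and B are pre-formed benzene rings; only the C-ring is built (second-to-last step), followed by global deallylation.

Assumption: the target has no stereocentres, so no enantiocontrol is needed; the only stereocentre in the route (C2 of diketone 18) is racemic and is destroyed on cyclisation.

**A-ring branch**

Step 1
Reactants: 1 resorcinol
Product: 2 1,3-bis(methoxymethoxy)benzene
Conditions: NaH, MOMCl, DMF, 0 °C → rt
Reagents that add atoms: chloromethyl methyl ether, COCCl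
Why: Williamson-type O-alkylation of both phenoxides; MOM is the directing group for the later lithiation and survives base, Ir catalysis and 190 °C.

Step 2
Reactants: 2
Product: 3 3,5-bis(methoxymethoxy)phenol
Conditions: [Ir(OMe)(cod)]2 (cat.), dtbpy, B2pin2, THF, 80 °C; then aq. NaOH, H2O2, 0 °C
Reagents that add atoms: bis(pinacolato)diboron, CC1(C)OB(OC1(C)C)B1OC(C)(C)C(C)(C)O1 (boron not retained); hydrogen peroxide, OO (supplies the O)
Why: Sterically controlled Ir-catalysed aromatic C–H borylation can only occur at C5, the one C–H with no ortho substituent, and boronate oxidation then gives the 1,3,5-trioxygenated ring.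

Step 3
Reactants: 3; 4 prenyl bromide (1-bromo-3-methylbut-2-ene)
Product: 5 1,3-bis(methoxymethoxy)-5-[(3-methylbut-2-en-1-yl)oxy]benzene
Conditions: K2CO3, DMF, rt
Reagents that add atoms: none (4 is a numbered reactant)
Why: Williamson ether synthesis on the only free phenol; O-alkylation is favoured with K2CO3 in a dipolar aprotic solvent.

**Side-chain branch**

Step 4
Reactants: 6 2-methylbut-3-en-2-ol; 7 trimethyl orthoacetate
Product: 8 methyl 5-methylhex-4-enoate
Conditions: EtCO2H (cat.), 110 → 140 °C, MeOH distilled off
Reagents that add atoms: none (both are numbered reactants)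
Why: Johnson–Claisen rearrangement; the mixed ketene acetal of the tertiary allylic alcohol undergoes a [3,3] shift to the γ,δ-unsaturated ester with the trisubstituted alkene.

Step 5
Reactants: 8
Product: 9 N-methoxy-N,5-dimethylhex-4-enamide
Conditions: MeNHOMe·HCl, i-PrMgCl, THF, −20 → 0 °C
Reagents that add atoms: N,O-dimethylhydroxylamine hydrochloride, CNOC.Cl
Why: Weinreb amide formation by aminolysis of the ester with the magnesium amide; the isolated alkene is inert.

**A-ring ketone**

Step 6
Reactants: 5; 9
Product: 10 1-[2,6-bis(methoxymethoxy)-4-[(3-methylbut-2-en-1-yl)oxy]phenyl]-5-methylhex-4-en-1-one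
Conditions: n-BuLi, THF, 0 °C, 1 h; then 9, −78 → 0 °C
Reagents that add atoms: none
Why: Directed ortho-metalation at the position flanked by two chelating MOM ethers (much stronger directors than the prenyl ether), then Weinreb ketone synthesis, which stops at the ketone via the chelated tetrahedral intermediate.

Step 7
Reactants: 10
Product: 11 1-[4-hydroxy-2,6-bis(methoxymethoxy)-3-(2-methylbut-3-en-2-yl)phenyl]-5-methylhex-4-en-1-one
Conditions: PhNEt2, 190 °C, Ar, 2–3 h
Reagents that add atoms: none
Why: Aromatic Claisen rearrangement transfers the prenyl group with allylic inversion to the ortho carbon as the 1,1-dimethylallyl group; the two ortho positions are equivalent and the para position is blocked by the acyl group, so no para (Claisen–Cope) product can form.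

Step 8
Reactants: 11
Product: 12 5-methyl-1-[2,4,6-trihydroxy-3-(2-methylbut-3-en-2-yl)phenyl]hex-4-en-1-one
Conditions: 2 M HCl, MeOH, 40 °C
Reagents that add atoms: none
Why: Acid-catalysed acetal cleavage of both MOM ethers (ortho to the ketone, hence labile); the vinyl and trisubstituted alkenes are not protonated by dilute methanolic HCl.

Step 9
Reactants: 12
Product: 13 1-[2-hydroxy-3-(2-methylbut-3-en-2-yl)-4,6-bis(prop-2-en-1-yloxy)phenyl]-5-methylhex-4-en-1-one
Conditions: allyl bromide (2.1 equiv), K2CO3, acetone, 50 °C
Reagents that add atoms: allyl bromide, C=CCBr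
Why: Regioselective Williamson O-allylation: the acidic para OH and the unhindered ortho OH react, while the OH wedged between the quaternary carbon and the carbonyl stays free as the hydrogen-bonded chelate (check: both OCH2 groups show NOE to the lone aromatic H).

**B-ring branch**

Step 10
Reactants: 1 resorcinol
Product: 14 2,4-dihydroxybenzaldehyde
Conditions: POCl3, DMF, MeCN, −15 °C → rt; then H2O, 50 °C
Reagents that add atoms: N,N-dimethylformamide, CN(C)C=O (formyl carbon); water, O (carbonyl oxygen)
Why: Vilsmeier–Haack formylation occurs at C4, para to one OH and ortho to the other; hydrolysis of the iminium salt gives the aldehyde.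

Step 11
Reactants: 14
Product: 15 2,4-bis(prop-2-en-1-yloxy)benzaldehyde
Conditions: allyl bromide (2.5 equiv), K2CO3, DMF, 60 °C
Reagents that add atoms: allyl bromide, C=CCBr
Why: Williamson etherification of both phenols; warming in DMF overcomes the hydrogen-bonded ortho OH.

Step 12
Reactants: 15
Product: 16 2,4-bis(prop-2-en-1-yloxy)benzoic acid
Conditions: NaClO2, NaH2PO4, 2-methyl-2-butene, t-BuOH/H2O, rt
Reagents that add atoms: sodium chlorite, [Na+].[O-]Cl=O
Why: Pinnick oxidation of the aldehyde; excess 2-methyl-2-butene scavenges HOCl so the allyl ethers are untouched.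

Step 13
Reactants: 16
Product: 17 2,4-bis(prop-2-en-1-yloxy)benzoyl chloride
Conditions: (COCl)2, DMF (cat.), CH2Cl2, 0 °C → rt; used crude
Reagents that add atoms: oxalyl chloride, O=C(Cl)C(=O)Cl
Why: Acid chloride formation through the Vilsmeier-type chloroiminium; allyl ethers tolerate the HCl released.

**Fragment coupling and endgame**

Step 14
Reactants: 13; 17
Product: 18 1-[2,4-bis(prop-2-en-1-yloxy)phenyl]-3-[2-hydroxy-3-(2-methylbut-3-en-2-yl)-4,6-bis(prop-2-en-1-yloxy)phenyl]-2-(3-methylbut-2-en-1-yl)propane-1,3-dione (racemic at C2; may exist partly as the cyclic hemiketal)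
Conditions: LiHMDS (3.2 equiv), THF, −78 → −20 °C; then 17, −78 °C → rt
Reagents that add atoms: none
Why: Claisen-type C-acylation of the lithium phenoxide–enolate dianion (one-pot Baker–Venkataraman variant) joins the two halves; the hindered phenoxide does not O-acylate competitively, and the new stereocentre is racemic and removed in the next step.

Step 15
Reactants: 18
Product: 19 5,7-bis(prop-2-en-1-yloxy)-2-[2,4-bis(prop-2-en-1-yloxy)phenyl]-8-(2-methylbut-3-en-2-yl)-3-(3-methylbut-2-en-1-yl)-4H-chromen-4-one
Conditions: p-TsOH·H2O (0.2 equiv), toluene, 70 °C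
Reagents that add atoms: none
Why: Acid-catalysed cyclodehydration of the o-hydroxyaryl 1,3-diketone; only the OH next to the 1,1-dimethylallyl group is free, so the ring oxygen and the 8-substitution are unambiguous, and allyl ethers are acid-stable.

Step 16
Reactants: 19
Product: 20 nigrasin I, 2-(2,4-dihydroxyphenyl)-5,7-dihydroxy-8-(2-methylbut-3-en-2-yl)-3-(3-methylbut-2-en-1-yl)-4H-chromen-4-one
Conditions: Pd(PPh3)4 (10 mol %), morpholine (excess), THF, rt, degassed
Reagents that add atoms: none
Why: Pd(0)-catalysed Tsuji–Trost deallylation of the four aryl allyl ethers with morpholine as allyl scavenger; the C-bound prenyl and 1,1-dimethylallyl groups have no leaving group and the neutral conditions avoid acid-induced cyclisation onto the free phenols.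

**Compound list**
1 | resorcinol | Oc1cccc(O)c1 | starting material
2 | 1,3-bis(methoxymethoxy)benzene | COCOc1cccc(OCOC)c1 | intermediate
3 | 3,5-bis(methoxymethoxy)phenol | COCOc1cc(O)cc(OCOC)c1 | intermediate
4 | prenyl bromide (1-bromo-3-methylbut-2-ene) | CC(C)=CCBr | starting material
5 | 1,3-bis(methoxymethoxy)-5-[(3-methylbut-2-en-1-yl)oxy]benzene | COCOc1cc(OCC=C(C)C)cc(OCOC)c1 | intermediate
6 | 2-methylbut-3-en-2-ol | C=CC(C)(C)O | starting material
7 | trimethyl orthoacetate | CC(OC)(OC)OC | starting material
8 | methyl 5-methylhex-4-enoate | COC(=O)CCC=C(C)C | intermediate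
9 | N-methoxy-N,5-dimethylhex-4-enamide | CON(C)C(=O)CCC=C(C)C | intermediate
10 | 1-[2,6-bis(methoxymethoxy)-4-[(3-methylbut-2-en-1-yl)oxy]phenyl]-5-methylhex-4-en-1-one | CC(C)=CCCC(=O)c1c(OCOC)cc(OCC=C(C)C)cc1OCOC | intermediate
11 | 1-[4-hydroxy-2,6-bis(methoxymethoxy)-3-(2-methylbut-3-en-2-yl)phenyl]-5-methylhex-4-en-1-one | CC(C)=CCCC(=O)c1c(OCOC)cc(O)c(C(C)(C)C=C)c1OCOC | intermediate
12 | 5-methyl-1-[2,4,6-trihydroxy-3-(2-methylbut-3-en-2-yl)phenyl]hex-4-en-1-one | CC(C)=CCCC(=O)c1c(O)cc(O)c(C(C)(C)C=C)c1O | intermediate
13 | 1-[2-hydroxy-3-(2-methylbut-3-en-2-yl)-4,6-bis(prop-2-en-1-yloxy)phenyl]-5-methylhex-4-en-1-one | CC(C)=CCCC(=O)c1c(OCC=C)cc(OCC=C)c(C(C)(C)C=C)c1O | intermediate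
14 | 2,4-dihydroxybenzaldehyde | O=Cc1ccc(O)cc1O | intermediate
15 | 2,4-bis(prop-2-en-1-yloxy)benzaldehyde | C=CCOc1ccc(C=O)c(OCC=C)c1 | intermediate
16 | 2,4-bis(prop-2-en-1-yloxy)benzoic acid | C=CCOc1ccc(C(=O)O)c(OCC=C)c1 | intermediate
17 | 2,4-bis(prop-2-en-1-yloxy)benzoyl chloride | C=CCOc1ccc(C(=O)Cl)c(OCC=C)c1 | intermediate
18 | 1-[2,4-bis(allyloxy)phenyl]-3-[2-hydroxy-3-(2-methylbut-3-en-2-yl)-4,6-bis(allyloxy)phenyl]-2-(3-methylbut-2-en-1-yl)propane-1,3-dione (racemic) | CC(C)=CCC(C(=O)c1ccc(OCC=C)cc1OCC=C)C(=O)c1c(OCC=C)cc(OCC=C)c(C(C)(C)C=C)c1O | intermediate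
19 | 5,7-bis(allyloxy)-2-[2,4-bis(allyloxy)phenyl]-8-(2-methylbut-3-en-2-yl)-3-(3-methylbut-2-en-1-yl)-4H-chromen-4-one | C=CC(C)(C)c1c(OCC=C)cc(OCC=C)c2c(=O)c(CC=C(C)C)c(-c3ccc(OCC=C)cc3OCC=C)oc12 | intermediate
20 | nigrasin I | C=CC(C)(C)c1c(O)cc(O)c2c(=O)c(CC=C(C)C)c(-c3ccc(O)cc3O)oc12 | target

**Totals**
Total step count: 16.
Longest linear sequence: 10 steps (1 → 2 → 3 → 5 → 10 → 11 → 12 → 13 → 18 → 19 → 20; steps 1, 2, 3, 6, 7, 8, 9, 14, 15, 16).

**Three steps most likely to fail**
- **Step 9 (which ortho OH stays free).** If the steric and chelation bias is insufficient, the wrong bis-allyl isomer forms and leads to the 6-substituted flavone. Fallback: move the para-blocking role from the acyl group to a bromine. Lithiate 2 at C2 and brominate, then borylate/oxidise, prenylate and run the Claisen (only ortho is possible). The phenol released is then itself the future ring oxygen. Introduce the ketone at the single remaining ring C–H by Mg-mediated ortho-formylation, addition of 4-methylpent-3-enylmagnesium bromide and oxidation, and remove the bromine reductively later. No selective protection is needed.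
- **Step 6 (lithiation in the presence of the prenyl ether).** Risks are lithiation next to the prenyl ether, ether cleavage by n-BuLi, and enolisation of the Weinreb amide. Fallback: reverse the order. Lithiate symmetric 2 at C2 (the only doubly flanked site) and acylate with 9 first, then install the para oxygen by Ir-catalysed borylation (only the C–H para to the acyl is unhindered) with amine N-oxide oxidation, then O-prenylate to reach the same 10.
- **Step 14 (C-acylation of a hindered, α-substituted dianion).** Risks are low conversion and N- or O-acylation. Fallback: form the same C–C bond by an aldol addition of the dianion of 13 to aldehyde 15, then oxidise the β-hydroxy ketone (Dess–Martin) to 18.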